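**Remark on the chemistry:** ring A is numbered C1 (acyl carbon) to C6 (the only ring CH) and the ketone carbon is C7. The target has no stereocentre; the only stereochemical element on the route is the E alkene of 3, 4, 5, 10, 11 and 12, which ends inside ring A.

## The problem

Gancaonin J (22) is a dihydrochalcone: ring B, a 4-hydroxyphenyl group, is joined through a saturated two-carbon chain to a ketone (C7) on ring A. Ring A is a resorcinol substituted at five of six carbons: C1 acyl, C2 OH, C3 prenyl, C4 OH, C5 prenyl, C6 H. Because there is no stereocentre, the task is purely regiochemical. One prenyl group must sit between the two oxygens (C3) and the other ortho to the C4 hydroxyl only (C5), without O-prenylation or over-alkylation, which is what direct prenylation of a resorcinol ketone tends to give. The two trisubstituted alkenes ortho to phenols are the fragile part. Brønsted and Lewis acids close them to 2,2-dimethylchromans, electrophilic halogen and oxidants attack them, and hydrogenation removes them. Friedel–Crafts acylation, ring halogenation and benzyl ethers are therefore excluded once the prenyl groups are in place, and the free resorcinol is easily oxidised. The enabling feature is the pattern around C4: its hydroxyl is flanked by both prenyl-bearing carbons and is meta to the C2 oxygen. An electrocyclic benzannulation lays down exactly this array from a ketene carbon (C4), the two carbons of an oxygenated alkyne (C3, C2) and a vinyl terminus (C5). After such a ring synthesis C1 is the only ring CH ortho to an oxygen (C6 is meta to both), so the acyl chain can be attached last without regiochemical doubt.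

## Retrosynthesis

**Unmasking, 22 from 21.** No skeletal bond is cut; the three phenols are carried as methoxymethyl ethers in 21. This acetal is chosen over benzyl (hydrogenolysis would saturate the prenyl groups) and methyl (Lewis-acid cleavage would cyclise them). It is also the group that directs the metalation one step earlier. The forward step must remove three acetals with dilute protic acid without closing a prenyl group onto a freed hydroxyl.

**C1–C7, 21 from 16 and 19.** The aryl–carbonyl bond is cut to give bis-acetal 16 and Weinreb amide 19, joined through aryllithium 20. The neighbouring cuts (C7–C8 or C8–C9) would first require an aldehyde or acetyl group on ring A, and then an oxidation or an enone reduction next to two prenyl alkenes. An acid-mediated acylation of the free resorcinol is excluded by the prenyl groups. The precursors are a tetrasubstituted benzene with no carbonyl and a simple ring B amide. The forward reaction needs lithiation at C1 only, which the C2 acetal oxygen should ensure, and a single addition to the amide.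

**Ring B piece, 19 from 18 from 17.** The acetal O–C bond and then the amide C–N bond are cut, leading to phloretic acid 17. Amide formation comes first because the hydroxylamine outcompetes the phenol, so 17 needs no prior protection. Both steps are routine.

**Oxygen groups of ring A, 16 from 15 from 14.** Two O–CH2 bonds and one O–Si bond are exchanged. The silyl ether that the ring synthesis delivers does not direct lithiation, so it is replaced by the acetal via resorcinol 15. This costs two steps and is the price of building the ring with a siloxyalkyne.

**Ring A, 14 from 5 and 9 (key disconnection).** Three ring bonds are cut: C3–C4, C1–C2 and C4–C5. This gives diazo ketone 5, which supplies C4, C1, C6, C5 and the C5 prenyl group, and siloxyalkyne 9, which supplies C3 with its prenyl group and C2 with its oxygen. The forward relay runs through vinylketene 10, cyclobutenone 11, dienylketene 12 and dienone 13. Against stepwise prenylation of a bought resorcinol, this cut places both prenyl groups and both oxygens in one operation. Each prenyl–ring bond already exists in a fragment, so no C- versus O-allylation or 3- versus 5-selectivity arises. A fully substituted arene becomes two acyclic chains. The forward reaction needs the ketene to be trapped by the ynol ether faster than it oligomerises, and it needs both prenyl alkenes to stay out of the chemistry.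

**Diazo ketone, 5 from 3 from 1.** The diazo group is removed to give enone 3 (via trifluoroacetyl diketone 4). The C3=C4 alkene of 3 is then cut by an olefination that joins a three-carbon acetonyl unit to aldehyde 2, made in the flask from alcohol 1. Diazo transfer to the methyl ketone is preferred to acylating a diazoalkane with an unsaturated acid chloride, which suffers dipolar addition to the enone. The forward steps must keep the skipped diene from moving into conjugation.

**Siloxyalkyne, 9 from 7 from 6 from 1.** The O–Si bond and the alkyne are cut back to ynolate 8 and ester 7. An ester-to-ynolate homologation turns RCO2Et into R–C≡C–O(–), so R must be the prenyl group itself. The correct ester is therefore the C6 β,γ-unsaturated ester 7. A γ,δ-unsaturated ester from an orthoester Claisen rearrangement would be one carbon too long and would place a homoprenyl group on ring A. Ester 7 comes from acid 6, and 6 from the same alcohol 1 that feeds the other fragment. The forward homologation must add to the ester carbonyl faster than it enolises the doubly activated CH2.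

## Roads not taken

**Alternative 1:** The two aryl–CH2 bonds of the prenyl groups are cut back to aryl ethers. The substrate is the 2,4-bis(1,1-dimethylallyl) ether A2 of a preformed dihydrochalcone whose ring B phenol is a pivalate. Heating should move both allyl units from oxygen to carbon by (3,3) shifts and give A1, one ester cleavage from 22.
- Merits: the ketone is installed on a plain resorcinol before any prenyl group exists, no organolithium or photochemistry is needed, and the sequence is probably shorter than the chosen one.
- Weak points: the O2 allyl group has a single free ortho site (C3), while the O4 group can go to C3 or C5. If the O4 group takes C3, the other must travel by an ortho-to-para relay, which delivers an inverted 1,1-dimethylallyl group at C5. The o-prenylphenols formed at the rearrangement temperature can close to chromans. Making a tertiary allyl ether on the chelated, hindered C2 hydroxyl is itself difficult.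
- Comparison: Alternative 1 is better on step count and cost. The chosen plan offers regiochemical certainty, since in 5 and 9 each prenyl group is already bonded to its future ring carbon, and it forms 14 under neutral conditions. It pays with a late C-acylation.

**Alternative 2:** The ring is cut at C1–C2 and C5–C6. A 1-methoxy-1,3-bis(trimethylsilyloxy)diene A4 carrying both prenyl groups would add across terminal ynone A5, which carries the whole chain and ring B. Loss of the methoxy and silyl groups on mild acidic work-up would give A3, the ring B silyl ether of 22.
- Merits: this is the most convergent plan. The ketone arrives with the dienophile, so no acylation after ring formation and no protecting-group exchange on ring A is needed.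
- Weak points: A4 is substituted at both C2 and C4. Such dienes reach the s-cis form with difficulty, form as geometric mixtures at the prenyl-bearing terminus, and with ynones tend to give open-chain conjugate adducts or simply desilylate. A4 needs sequential γ- and α-prenylation of an acetoacetate and double silylation of a hindered keto ester. A5 is prone to polymerisation.
- Comparison: in step count Alternative 2 is clearly better. The chosen plan has unhindered reacting termini (monosubstituted in both 10 and 9) and a close reaction class for the ring-forming step, at the price of roughly four extra steps for the C1 acyl group.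

**Alternative 3:** The cut is on both sides of C7. A palladium-catalysed carbonylative Suzuki–Miyaura coupling would join ring A aryl iodide A7, the inserted carbonyl carbon and B-alkyl borane A8, giving A6, which is the same compound as 21.
- Merits: the conditions are mild and nearly neutral, no aryllithium meets an enolisable amide, and the ketone is made in one operation.
- Weak points: this is an end game only. A7 still requires ring A with both prenyl groups, and then an iodine at C1. Electrophilic iodination of a prenylated electron-rich arene is not chemoselective, so the iodine would come from the same lithiation that gives 20, adding a step. The aryl iodide is hindered and ortho-oxygenated. A8 must be free of excess hydroborating agent, which would attack the prenyl alkenes.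
- Comparison: the two plans meet at the same penultimate compound. The chosen plan reaches it from 16 in one operation instead of two. Alternative 3 is the better option if 20 enolises 19 instead of adding, but it does not address ring A, which step 6 of the chosen plan does.

Key step: step 6

## Route

Step 1
Reactants: 1 4-methylpent-3-en-1-ol
Product: 3 (3E)-7-methylocta-3,6-dien-2-one, via 4-methylpent-3-enal 2 (not isolated)
Conditions: Dess–Martin periodinane, Ph3P=CHC(O)CH3 (2.5 equiv), CH2Cl2, 0 °C to rt
Reagents that add atoms: 1-(triphenylphosphoranylidene)propan-2-one, CC(=O)C=P(c1ccccc1)(c1ccccc1)c1ccccc1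
Why: Tandem oxidation–Wittig olefination traps the volatile, isomerisation-prone β,γ-unsaturated aldehyde 2 as it forms; the oxidant leaves the trisubstituted alkene alone, and the stabilised acyl ylide should give the E enone without added base.

Step 2
Reactants: 3 (3E)-7-methylocta-3,6-dien-2-one
Product: 5 (3E)-1-diazo-7-methylocta-3,6-dien-2-one, via trifluoroacetyl diketone 4 (not isolated)
Conditions: LiN(SiMe3)2, THF, −78 °C; CF3CO2CH2CF3; aq HCl work-up (crude); then CH3SO2N3, Et3N, H2O, MeCN, rt
Reagents that add atoms: methanesulfonyl azide, CS(=O)(=O)N=[N+]=[N-]
Why: Detrifluoroacetylative diazo transfer: kinetic deprotonation at the methyl group (cross-conjugated enolate) should be preferred to the doubly allylic C5 hydrogens, Claisen acylation activates that carbon, and azide transfer with loss of the trifluoroacetyl group as its sulfonamide gives the diazo ketone without touching either alkene.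

Step 3
Reactants: 1 4-methylpent-3-en-1-ol
Product: 6 4-methylpent-3-enoic acid
Conditions: TEMPO (cat.), PhI(OAc)2, MeCN/H2O (1:1), rt
Reagents that add atoms: water, O
Why: Nitroxyl-catalysed oxidation takes the primary alcohol through the aldehyde hydrate to the acid under near-neutral conditions that should neither move the β,γ-alkene nor lactonise the product, as strongly acidic oxidants might.

Step 4
Reactants: 6 4-methylpent-3-enoic acid
Product: 7 ethyl 4-methylpent-3-enoate
Conditions: EtI, K2CO3, DMF, rt
Reagents that add atoms: iodoethane, CCI
Why: Carboxylate O-alkylation (SN2) avoids the acid of a Fischer esterification, under which this acid closes to the γ-lactone; the weak base should not bring the alkene into conjugation.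

Step 5
Reactants: 7 ethyl 4-methylpent-3-enoate
Product: 9 triisopropyl[(5-methylhex-4-en-1-yn-1-yl)oxy]silane, via lithium ynolate 8 (not isolated)
Conditions: CH2Br2, lithium 2,2,6,6-tetramethylpiperidide, THF, −78 °C; then n-BuLi, −78 °C to rt; then i-Pr3SiCl, −78 °C to rt
Reagents that add atoms: dibromomethane, BrCBr; chlorotriisopropylsilane, CC(C)[Si](Cl)(C(C)C)C(C)C
Why: Kowalski ester-to-ynolate homologation: dibromomethyllithium adds to the ester, the dibromo ketone enolate undergoes bromine–lithium exchange and 1,2-shift of the prenyl group to give ynolate 8, and the bulky chlorosilane traps it on oxygen. The group R of RCO2Et ends on the alkyne carbon remote from oxygen, so the C6 ester gives the prenyl-substituted siloxyalkyne.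

Step 6
Reactants: 5 (3E)-1-diazo-7-methylocta-3,6-dien-2-one; 9 triisopropyl[(5-methylhex-4-en-1-yn-1-yl)oxy]silane
Product: 14 2,6-bis(3-methylbut-2-en-1-yl)-3-[(triisopropylsilyl)oxy]phenol, via vinylketene 10 (not isolated), via vinylcyclobutenone 11 (not isolated), via dienylketene 12 (not isolated), via cyclohexadienone 13 (not isolated)
Conditions: hν (254 nm, quartz), ClCH2CH2Cl, rt, until 5 is consumed; then 80 °C
Reagents that add atoms: none
Why: Irradiation expels N2 from 5 and the alkenyl group migrates (photochemical Wolff rearrangement) to give vinylketene 10 with the E alkene intact. The electron-rich siloxyalkyne adds to the ketene C=C bond in a polar (2+2) cycloaddition in which its nucleophilic prenyl-bearing carbon bonds to the ketene carbonyl carbon (C3–C4) and its oxygen-bearing carbon to the former diazo carbon (C1–C2), giving cyclobutenone 11. Four-electron conrotatory opening of 11 gives dienylketene 12, and ring A closes by six-electron disrotatory electrocyclisation between the ketene carbon and the vinyl terminus (C4–C5) to dienone 13, which tautomerises to phenol 14; the opening is reversible, so the geometry that cannot cyclise is recycled. This is the Danheiser benzannulation in its diazo ketone variant with trialkylsilyloxyalkynes, the established route to 2-substituted resorcinol monosilyl ethers. No stereocentre is created in the product, since the sp3 carbons of 11 and 13 are lost on aromatisation. The required regiochemistry (silyloxy meta to the new hydroxyl, both prenyl groups flanking it) follows from the ketene/ynol ether polarity alone. Chemoselectivity rests on the ynol ether being far more reactive towards the ketene than either trisubstituted alkene, and the E geometry of 5 keeps its own prenyl alkene out of reach of the ketene. Irradiation is stopped once 5 is gone and remaining 11 is converted by heating, to limit light exposure of the o-prenylphenol.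

Step 7
Reactants: 14 2,6-bis(3-methylbut-2-en-1-yl)-3-[(triisopropylsilyl)oxy]phenol
Product: 15 2,4-bis(3-methylbut-2-en-1-yl)benzene-1,3-diol
Conditions: Bu4NF, AcOH, THF, 0 °C
Reagents that add atoms: none
Why: Fluoride cleavage of the aryl silyl ether; acetic acid buffers the oxidation-prone resorcinolate and is too weak to cyclise the prenyl groups.

Step 8
Reactants: 15 2,4-bis(3-methylbut-2-en-1-yl)benzene-1,3-diol
Product: 16 1,3-bis(methoxymethoxy)-2,4-bis(3-methylbut-2-en-1-yl)benzene
Conditions: NaH, CH3OCH2Cl, DMF, 0 °C to rt
Reagents that add atoms: chloromethyl methyl ether, COCCl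
Why: O-Alkylation of both phenoxides; the strong base is used because the C4 hydroxyl is flanked by two prenyl groups. The C2 acetal becomes the directing group for metalation.

Step 9
Reactants: 17 3-(4-hydroxyphenyl)propanoic acid (phloretic acid)
Product: 18 3-(4-hydroxyphenyl)-N-methoxy-N-methylpropanamide
Conditions: MeNHOMe·HCl, EDC·HCl, HOBt (cat.), N-methylmorpholine, CH2Cl2, 0 °C to rt
Reagents that add atoms: N,O-dimethylhydroxylamine hydrochloride, CNOC.Cl
Why: Carbodiimide-mediated amide coupling; the hydroxylamine is a much better nucleophile than the phenol, so the phenol can stay free at this stage.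

Step 10
Reactants: 18 3-(4-hydroxyphenyl)-N-methoxy-N-methylpropanamide
Product: 19 N-methoxy-3-[4-(methoxymethoxy)phenyl]-N-methylpropanamide
Conditions: CH3OCH2Cl, i-Pr2NEt, CH2Cl2, 0 °C to rt
Reagents that add atoms: chloromethyl methyl ether, COCCl
Why: Base-mediated O-alkylation of the phenol; the acetal tolerates the aryllithium of the next step and leaves in the same final operation as the ring A acetals.

Step 11
Reactants: 16 1,3-bis(methoxymethoxy)-2,4-bis(3-methylbut-2-en-1-yl)benzene; 19 N-methoxy-3-[4-(methoxymethoxy)phenyl]-N-methylpropanamide
Product: 21 1-[2,4-bis(methoxymethoxy)-3,5-bis(3-methylbut-2-en-1-yl)phenyl]-3-[4-(methoxymethoxy)phenyl]propan-1-one, via aryllithium 20 (not isolated)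
Conditions: n-BuLi, TMEDA, THF, −20 to 0 °C; then 19, −78 to 0 °C; aq NH4Cl
Reagents that add atoms: none
Why: Directed ortho-metalation: C1–H is the only ring hydrogen ortho to an acetal oxygen (C6–H is meta to both), so coordination of the base to the C2 methoxymethoxy group should deliver aryllithium 20. Addition to the Weinreb amide stops at the chelated tetrahedral lithium adduct, which releases the ketone only on work-up (Weinreb ketone synthesis).

Step 12
Reactants: 21 1-[2,4-bis(methoxymethoxy)-3,5-bis(3-methylbut-2-en-1-yl)phenyl]-3-[4-(methoxymethoxy)phenyl]propan-1-one
Product: 22 Gancaonin J, 1-[2,4-dihydroxy-3,5-bis(3-methylbut-2-en-1-yl)phenyl]-3-(4-hydroxyphenyl)propan-1-one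
Conditions: 3 M aq HCl, MeOH, rt to 40 °C
Reagents that add atoms: none
Why: Acid-catalysed acetal exchange with methanol removes all three methoxymethyl groups; dilute HCl in methanol is the usual finish for prenylated polyphenols and is kept mild and short so that the prenyl groups do not close onto the freed hydroxyls.

## Compound list

1 | 4-methylpent-3-en-1-ol | CC(C)=CCCO | starting material
2 | 4-methylpent-3-enal | CC(C)=CCC=O | intermediate (not isolated)
3 | (3E)-7-methylocta-3,6-dien-2-one | CC(C)=CC/C=C/C(C)=O | intermediate
4 | (5E)-1,1,1-trifluoro-9-methyldeca-5,8-diene-2,4-dione | CC(C)=CC/C=C/C(=O)CC(=O)C(F)(F)F | intermediate (not isolated)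
5 | (3E)-1-diazo-7-methylocta-3,6-dien-2-one | CC(C)=CC/C=C/C(=O)C=[N+]=[N-] | intermediate
6 | 4-methylpent-3-enoic acid | CC(C)=CCC(=O)O | intermediate
7 | ethyl 4-methylpent-3-enoate | CCOC(=O)CC=C(C)C | intermediate
8 | lithium 5-methylhex-4-en-1-yn-1-olate | [Li+].[O-]C#CCC=C(C)C | intermediate (not isolated)
9 | triisopropyl[(5-methylhex-4-en-1-yn-1-yl)oxy]silane | CC(C)=CCC#CO[Si](C(C)C)(C(C)C)C(C)C | intermediate
10 | (3E)-7-methylocta-1,3,6-trien-1-one | CC(C)=CC/C=C/C=C=O | intermediate (not isolated)
11 | 4-[(1E)-5-methylhexa-1,4-dien-1-yl]-2-(3-methylbut-2-en-1-yl)-3-[(triisopropylsilyl)oxy]cyclobut-2-en-1-one (racemic) | CC(C)=CC/C=C/C1C(=O)C(CC=C(C)C)=C1O[Si](C(C)C)(C(C)C)C(C)C | intermediate (not isolated)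
12 | (3E,5E)-9-methyl-2-(3-methylbut-2-en-1-yl)-3-[(triisopropylsilyl)oxy]deca-1,3,5,8-tetraen-1-one (chain carbons C2 and C5 cis across C3=C4) | O=C=C(CC=C(C)C)/C(O[Si](C(C)C)(C(C)C)C(C)C)=C\C=C\CC=C(C)C | intermediate (not isolated)
13 | 2,6-bis(3-methylbut-2-en-1-yl)-3-[(triisopropylsilyl)oxy]cyclohexa-2,4-dien-1-one (racemic) | CC(C)=CCC1C=CC(O[Si](C(C)C)(C(C)C)C(C)C)=C(CC=C(C)C)C1=O | intermediate (not isolated)
14 | 2,6-bis(3-methylbut-2-en-1-yl)-3-[(triisopropylsilyl)oxy]phenol | CC(C)=CCc1ccc(O[Si](C(C)C)(C(C)C)C(C)C)c(CC=C(C)C)c1O | intermediate
15 | 2,4-bis(3-methylbut-2-en-1-yl)benzene-1,3-diol | CC(C)=CCc1ccc(O)c(CC=C(C)C)c1O | intermediate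
16 | 1,3-bis(methoxymethoxy)-2,4-bis(3-methylbut-2-en-1-yl)benzene | COCOc1ccc(CC=C(C)C)c(OCOC)c1CC=C(C)C | intermediate
17 | 3-(4-hydroxyphenyl)propanoic acid (phloretic acid) | O=C(O)CCc1ccc(O)cc1 | starting material
18 | 3-(4-hydroxyphenyl)-N-methoxy-N-methylpropanamide | CON(C)C(=O)CCc1ccc(O)cc1 | intermediate
19 | N-methoxy-3-[4-(methoxymethoxy)phenyl]-N-methylpropanamide | CON(C)C(=O)CCc1ccc(OCOC)cc1 | intermediate
20 | [2,4-bis(methoxymethoxy)-3,5-bis(3-methylbut-2-en-1-yl)phenyl]lithium | [Li]c1cc(CC=C(C)C)c(OCOC)c(CC=C(C)C)c1OCOC | intermediate (not isolated)
21 | 1-[2,4-bis(methoxymethoxy)-3,5-bis(3-methylbut-2-en-1-yl)phenyl]-3-[4-(methoxymethoxy)phenyl]propan-1-one | COCOc1ccc(CCC(=O)c2cc(CC=C(C)C)c(OCOC)c(CC=C(C)C)c2OCOC)cc1 | intermediate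
22 | Gancaonin J, 1-[2,4-dihydroxy-3,5-bis(3-methylbut-2-en-1-yl)phenyl]-3-(4-hydroxyphenyl)propan-1-one | CC(C)=CCc1cc(C(=O)CCc2ccc(O)cc2)c(O)c(CC=C(C)C)c1O | target

## Step count and least certain steps

Total step count: 12. Longest linear sequence: 8 steps (steps 3, 4, 5, 6, 7, 8, 11, 12, from alcohol 1 through the siloxyalkyne branch). The diazo ketone branch (steps 1, 2) and the ring B branch (steps 9, 10) are convergent.

**Step 6 (key step).**
- What may go wrong: vinylketene 10 may be captured inefficiently by 9, through ketene oligomerisation or hydrolytic loss of the siloxyalkyne by traces of acid or water. Secondary photochemistry may also erode the material, either excited-state cyclisation of the o-prenylphenol product onto its alkene or photoisomerisation of the skipped diene of 5 before nitrogen loss.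
- Fallback: give up the ring synthesis and assemble 16 by two metalation/prenylation events on a bought resorcinol. It cannot set out from a numbered compound, because none before 16 contains ring A. It starts from purchased 4-bromoresorcinol F1 and comes back to the route at 16, bypassing 5, 9, 14 and 15.
- F1 is protected with chloromethyl methyl ether and i-Pr2NEt to give 1-bromo-2,4-bis(methoxymethoxy)benzene F2.
- Bromine–lithium exchange with n-BuLi at −78 °C, transmetalation with CuI and addition of prenyl bromide gives 2,4-bis(methoxymethoxy)-1-(3-methylbut-2-en-1-yl)benzene F3.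
- Lithiation of F3 with n-BuLi at 0 °C should occur at the CH between the two acetal oxygens, the most activated ring position. The same CuI/prenyl bromide sequence then gives 16.

**Step 5.**
- What may go wrong: α-deprotonation of the β,γ-unsaturated ester 7, whose CH2 is both allylic and next to the carbonyl, may compete with carbonyl addition of the carbenoid. This would lead to enolate self-condensation or alkene migration. Silylation of 8 on carbon instead of oxygen is a second risk.
- Fallback: reach the same ynolate by oxidising an acetylide, so that no ester is involved. It sets out from alcohol 1 and comes back at 9 through ynolate 8, bypassing 6 and 7.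
- 1 is oxidised to aldehyde 2 as in step 1 (without the ylide), and 2 is treated directly with CBr4 and PPh3 (Corey–Fuchs olefination) to give 1,1-dibromo-5-methylhexa-1,4-diene F4.
- Two equivalents of n-BuLi at −78 °C convert F4 into lithium 5-methylhex-4-en-1-ynide F5.
- F5 is oxidised in the same flask with lithium tert-butyl peroxide (from t-BuOOH and LiN(SiMe3)2) to ynolate 8, which is silylated on oxygen with i-Pr3SiOSO2CF3 to give 9.

**Step 11.**
- What may go wrong: lateral lithiation at the benzylic, allylic CH2 of a prenyl group (the C3 one lies between two coordinating acetals) may compete with ring lithiation at C1. Aryllithium 20 may also enolise amide 19 instead of adding.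
- Fallback: introduce the C1 carbon electrophilically, with no ring deprotonation. It sets out from resorcinol 15 and comes back at ketone 21, bypassing 16 and 20.
- Casnati–Skattebøl ortho-formylation of 15 (MgCl2, Et3N, paraformaldehyde, MeCN, reflux) can only reach C1, the single free position ortho to a hydroxyl. It gives 2,4-dihydroxy-3,5-bis(3-methylbut-2-en-1-yl)benzaldehyde F6.
- NaH and chloromethyl methyl ether give 2,4-bis(methoxymethoxy)-3,5-bis(3-methylbut-2-en-1-yl)benzaldehyde F7.
- For the side chain, purchased 2-(4-hydroxyphenyl)ethanol F8 is protected at the phenol (K2CO3, chloromethyl methyl ether, acetone) to 2-[4-(methoxymethoxy)phenyl]ethanol F9. Appel bromination (CBr4, PPh3) gives 1-(2-bromoethyl)-4-(methoxymethoxy)benzene F10, and magnesium in THF gives {2-[4-(methoxymethoxy)phenyl]ethyl}magnesium bromide F11.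
- Addition of F11 to F7 gives 1-[2,4-bis(methoxymethoxy)-3,5-bis(3-methylbut-2-en-1-yl)phenyl]-3-[4-(methoxymethoxy)phenyl]propan-1-ol F12, and Dess–Martin oxidation of F12 gives 21.

**Step 2.**
- What may go wrong: deprotonation of 3 at the doubly allylic C5 instead of the methyl group would lead to acylation at the wrong carbon or to the conjugated dienone. Base-induced alkene migration during the azide transfer is a second risk.
- Fallback: form the enone and the diazo ketone in one olefination, so that the skipped dienone is never enolised. It sets out from alcohol 1 (through aldehyde 2, generated as in step 1) and comes back at 5, bypassing 3 and 4.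
- Aldehyde 2 is condensed with the known reagent diethyl (3-diazo-2-oxopropyl)phosphonate F13 in a Horner–Wadsworth–Emmons reaction under Masamune–Roush conditions (LiCl, i-Pr2NEt, MeCN). This should give the E diazo ketone 5 directly.

## Further compounds

F1 | step 6 | 4-bromoresorcinol (purchased) | Oc1ccc(Br)c(O)c1
F2 | step 6 | 1-bromo-2,4-bis(methoxymethoxy)benzene | COCOc1ccc(Br)c(OCOC)c1
F3 | step 6 | 2,4-bis(methoxymethoxy)-1-(3-methylbut-2-en-1-yl)benzene | COCOc1ccc(CC=C(C)C)c(OCOC)c1
F4 | step 5 | 1,1-dibromo-5-methylhexa-1,4-diene | CC(C)=CCC=C(Br)Br
F5 | step 5 | lithium 5-methylhex-4-en-1-ynide | [Li]C#CCC=C(C)C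
F6 | step 11 | 2,4-dihydroxy-3,5-bis(3-methylbut-2-en-1-yl)benzaldehyde | CC(C)=CCc1cc(C=O)c(O)c(CC=C(C)C)c1O
F7 | step 11 | 2,4-bis(methoxymethoxy)-3,5-bis(3-methylbut-2-en-1-yl)benzaldehyde | COCOc1c(C=O)cc(CC=C(C)C)c(OCOC)c1CC=C(C)C
F8 | step 11 | 2-(4-hydroxyphenyl)ethanol (purchased) | OCCc1ccc(O)cc1
F9 | step 11 | 2-[4-(methoxymethoxy)phenyl]ethanol | COCOc1ccc(CCO)cc1
F10 | step 11 | 1-(2-bromoethyl)-4-(methoxymethoxy)benzene | COCOc1ccc(CCBr)cc1
F11 | step 11 | {2-[4-(methoxymethoxy)phenyl]ethyl}magnesium bromide | COCOc1ccc(CC[Mg]Br)cc1
F12 | step 11 | 1-[2,4-bis(methoxymethoxy)-3,5-bis(3-methylbut-2-en-1-yl)phenyl]-3-[4-(methoxymethoxy)phenyl]propan-1-ol (racemic) | COCOc1ccc(CCC(O)c2cc(CC=C(C)C)c(OCOC)c(CC=C(C)C)c2OCOC)cc1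
F13 | step 2 | diethyl (3-diazo-2-oxopropyl)phosphonate | CCOP(=O)(CC(=O)C=[N+]=[N-])OCC
A1 | alternative 1 | 4-{3-[2,4-dihydroxy-3,5-bis(3-methylbut-2-en-1-yl)phenyl]-3-oxopropyl}phenyl pivalate (ring B O-pivaloyl Gancaonin J) | CC(C)=CCc1cc(C(=O)CCc2ccc(OC(=O)C(C)(C)C)cc2)c(O)c(CC=C(C)C)c1O
A2 | alternative 1 | 4-{3-[2,4-bis(2-methylbut-3-en-2-yloxy)phenyl]-3-oxopropyl}phenyl pivalate | C=CC(C)(C)Oc1ccc(C(=O)CCc2ccc(OC(=O)C(C)(C)C)cc2)c(OC(C)(C)C=C)c1
A3 | alternative 2 | 3-[4-(tert-butyldimethylsilyloxy)phenyl]-1-[2,4-dihydroxy-3,5-bis(3-methylbut-2-en-1-yl)phenyl]propan-1-one (ring B O-silyl Gancaonin J) | CC(C)=CCc1cc(C(=O)CCc2ccc(O[Si](C)(C)C(C)(C)C)cc2)c(O)c(CC=C(C)C)c1O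
A4 | alternative 2 | 1-methoxy-2,4-bis(3-methylbut-2-en-1-yl)-1,3-bis(trimethylsilyloxy)buta-1,3-diene | COC(O[Si](C)(C)C)=C(CC=C(C)C)C(O[Si](C)(C)C)=CCC=C(C)C
A5 | alternative 2 | 5-[4-(tert-butyldimethylsilyloxy)phenyl]pent-1-yn-3-one | C#CC(=O)CCc1ccc(O[Si](C)(C)C(C)(C)C)cc1
A6 | alternative 3 | tris-O-methoxymethyl Gancaonin J (identical with 21) | COCOc1ccc(CCC(=O)c2cc(CC=C(C)C)c(OCOC)c(CC=C(C)C)c2OCOC)cc1
A7 | alternative 3 | 1-iodo-2,4-bis(methoxymethoxy)-3,5-bis(3-methylbut-2-en-1-yl)benzene | COCOc1c(I)cc(CC=C(C)C)c(OCOC)c1CC=C(C)C
A8 | alternative 3 | 9-{2-[4-(methoxymethoxy)phenyl]ethyl}-9-borabicyclo[3.3.1]nonane | COCOc1ccc(CCB2C3CCCC2CCC3)cc1
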